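**Assumptions (one line each)**
- Methyl 3-bromo-1H-pyrrole-2-carboxylate (6) is taken as commercially available.
- The target SMILES has no stereocentres, so no stereocontrol is needed. The 2-hydroxyindole is the lactim tautomer of the 3-substituted oxindole. The oxindole carbon C3 is epimerisable and racemises instantly, so the compound is a single achiral structure as drawn. The lactam form is the likely resting form.

**Retrosynthesis**
- Final steps: remove the benzyl ether (hydrogenolysis) and the ester and N-Ts groups (saponification) from a fully assembled 2,3,5-trisubstituted pyrrole.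
- The oxindole C3–pyrrole C3 bond comes from Pd-catalysed α-arylation of oxindole with a 3-bromopyrrole.
- The indole C3–pyrrole C5 bond comes from Suzuki coupling of a pyrrole 5-Bpin (made by Ir C–H borylation) with a 3-iodoindole.
- No ring is constructed; the pyrrole, indole and oxindole rings all come from commercial materials. The 3-iodoindole fragment is made from 5-benzyloxyindole in two steps.

**Route**

**Step 1**
Reactants: 1 (5-benzyloxyindole); 2 (N-iodosuccinimide)
Product: 3 (5-benzyloxy-3-iodo-1H-indole)
Conditions: NIS, DMF, 0 °C, 30 min; crude used at once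
Reagents that add atoms: NIS, O=C1CCC(=O)N1I
Why: Electrophilic iodination (SEAr) occurs at the most nucleophilic indole position, C3.

**Step 2**
Reactants: 3; 4 (p-toluenesulfonyl chloride)
Product: 5 (5-benzyloxy-3-iodo-1-tosylindole)
Conditions: NaH, TsCl, DMF, 0 °C to rt
Reagents that add atoms: TsCl, Cc1ccc(cc1)S(=O)(=O)Cl
Why: N-sulfonylation stabilises the labile 3-iodoindole and survives the later Pd and strong-base steps. It is cleaved in Step 6.

**Step 3**
Reactants: 6 (methyl 3-bromo-1H-pyrrole-2-carboxylate); 7 (B2pin2)
Product: 8 (methyl 3-bromo-5-(4,4,5,5-tetramethyl-1,3,2-dioxaborolan-2-yl)-1H-pyrrole-2-carboxylate)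
Conditions: B2pin2 (0.6 equiv), [Ir(OMe)(cod)]2 (1.5 mol%), dtbpy (3 mol%), THF, 80 °C
Reagents that add atoms: B2pin2, CC1(C)OB(OC1(C)C)B1OC(C)(C)C(C)(C)O1
Why: Ir-catalysed C–H borylation of 2-substituted N–H pyrroles goes to the unhindered α C5–H. The 3-Br blocks C4 sterically and is untouched, so this is regioselective. No stereocentre is involved.

**Step 4**
Reactants: 8; 5
Product: 9 (methyl 3-bromo-5-[5-benzyloxy-1-tosylindol-3-yl]-1H-pyrrole-2-carboxylate)
Conditions: Pd(PPh3)4 (5 mol%), aq. Na2CO3, DME, 70 °C
Reagents that add atoms: none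
Why: Suzuki–Miyaura coupling is chemoselective for the 3-iodoindole over the electron-poor, deactivated 3-bromopyrrole. No stereocentre is involved.

**Step 5**
Reactants: 9; 10 (oxindole, 1.5 equiv)
Product: 11 (methyl 5-[5-benzyloxy-1-tosylindol-3-yl]-3-(2-oxoindolin-3-yl)-1H-pyrrole-2-carboxylate)
Conditions: Pd2(dba)3 (2.5 mol%), XPhos (10 mol%), LiHMDS (4.5 equiv), THF/toluene, 80 °C
Reagents that add atoms: none (the oxindole is a reactant)
Why: Pd-catalysed enolate α-arylation (Buchwald–Hartwig type) of the oxindole C3 anion with the bromopyrrole. The new oxindole C3 centre is epimerisable and irrelevant to the achiral target.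

**Step 6**
Reactants: 11
Product: 12 (5-[5-benzyloxy-1H-indol-3-yl]-3-(2-oxoindolin-3-yl)-1H-pyrrole-2-carboxylic acid)
Conditions: NaOH (10 equiv), MeOH/THF/H2O, 65 °C, under argon; then 1 M HCl to pH 3
Reagents that add atoms: sodium hydroxide, [Na+].[OH-], and water, O (the carboxylic acid oxygen comes from hydroxide/water)
Why: Base-mediated ester saponification and N-desulfonylation (hydroxide attack at sulfur) are done in one pot. The oxindole lactam survives (any ring-opened amino acid relactamises on acidification), and the benzyl ether is inert.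

**Step 7**
Reactants: 12
Product: 13 (violaceinic acid, target)
Conditions: H2 (1 atm), 10% Pd/C, MeOH/EtOAc, rt
Reagents that add atoms: none (H2 only adds hydrogen)
Why: Hydrogenolysis of the aryl benzyl ether (toluene is lost) unmasks the 5-OH. Pyrrole, indole and oxindole are not reduced at 1 atm H2. This is done last because the free 5-hydroxyindole is air- and base-sensitive.

**Self-check**
- The target has a pyrrole with C2 CO2H, C3 oxindol-3-yl (drawn as 2-hydroxyindole) and C5 5-hydroxyindol-3-yl, with C4–H. Compound 13 matches this substitution.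
- Atom balance holds at every step:
  - 1 + I → 3
  - 3 + Ts – H → 5
  - 6 + Bpin – H → 8
  - 8 + 5 → 9 + I–Bpin
  - 9 + 10 – HBr → 11
  - 11 – Ts – CH3 (ester → acid) → 12
  - 12 – Bn + H → 13
- Protecting groups survive the steps that precede their removal. The Ts group survives Steps 4–5 and the Bn group survives Steps 4–6. The 3-Br is not consumed by Step 3 or Step 4.
- The only potential stereocentre (the oxindole C3 in the lactam form) is intentionally labile, and the target SMILES has none.

**Compound list**
1 | 5-benzyloxyindole | O(Cc1ccccc1)c1ccc2[nH]ccc2c1 | starting material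
2 | N-iodosuccinimide | O=C1CCC(=O)N1I | reagent
3 | 5-benzyloxy-3-iodo-1H-indole | O(Cc1ccccc1)c1ccc2[nH]cc(I)c2c1 | intermediate
4 | p-toluenesulfonyl chloride | Cc1ccc(cc1)S(=O)(=O)Cl | reagent
5 | 5-benzyloxy-3-iodo-1-tosylindole | Cc1ccc(cc1)S(=O)(=O)n1cc(I)c2cc(OCc3ccccc3)ccc21 | intermediate
6 | methyl 3-bromo-1H-pyrrole-2-carboxylate | COC(=O)c1[nH]ccc1Br | starting material
7 | bis(pinacolato)diboron | CC1(C)OB(OC1(C)C)B1OC(C)(C)C(C)(C)O1 | reagent
8 | methyl 3-bromo-5-Bpin-1H-pyrrole-2-carboxylate | COC(=O)c1[nH]c(B2OC(C)(C)C(C)(C)O2)cc1Br | intermediate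
9 | methyl 3-bromo-5-[5-benzyloxy-1-tosylindol-3-yl]-1H-pyrrole-2-carboxylate | COC(=O)c1[nH]c(cc1Br)-c1cn(S(=O)(=O)c2ccc(C)cc2)c2ccc(OCc3ccccc3)cc12 | intermediate
10 | oxindole (indolin-2-one) | O=C1Cc2ccccc2N1 | starting material
11 | methyl 5-[5-benzyloxy-1-tosylindol-3-yl]-3-(2-oxoindolin-3-yl)-1H-pyrrole-2-carboxylate | COC(=O)c1[nH]c(cc1C1C(=O)Nc2ccccc12)-c1cn(S(=O)(=O)c2ccc(C)cc2)c2ccc(OCc3ccccc3)cc12 | intermediate
12 | 5-[5-benzyloxy-1H-indol-3-yl]-3-(2-oxoindolin-3-yl)-1H-pyrrole-2-carboxylic acid | OC(=O)c1[nH]c(cc1C1C(=O)Nc2ccccc12)-c1c[nH]c2ccc(OCc3ccccc3)cc12 | intermediate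
13 | violaceinic acid (drawn as the 2-hydroxyindole tautomer; the oxindole form is the same compound) | O=C(O)c1[nH]c(-c2c[nH]c3ccc(O)cc23)cc1-c1c(O)[nH]c2ccccc12 | target

**Totals**
- Total steps: 7.
- Longest linear sequence: 6 steps (1 → 3 → 5 → 9 → 11 → 12 → 13).

**Three steps most likely to fail**
1. **Step 5 (oxindole α-arylation).** The free pyrrole N–H and the 3-bromopyrrole are poor partners, and the product can be arylated a second time.
   - Fallback: change the approach. Suzuki-couple the bromopyrrole with an N-protected indol-3-yl Bpin first. Then oxidise the indole to the oxindole (NBS, aq. t-BuOH, then Zn/AcOH) before the 5-hydroxyindole is installed.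
2. **Steps 3 and 4 (C–H borylation and Suzuki coupling).** The free N–H pyrrol-2-yl Bpin is prone to protodeboronation, and the AB-type monomer can self-couple.
   - Fallback: skip boron. Do a direct Pd-catalysed C5–H arylation of compound 6 with iodoindole 5 (Pd(OAc)2, PPh3 or a carbonate base, DMA), or use N-Boc-protected pyrrole.
3. **Step 6 (hot aqueous base).** The hindered 3-aryl pyrrole methyl ester needs forcing conditions, and the 3-aryl oxindole enolate is air-sensitive (3-hydroxylation, dimerisation).
   - Fallback: use the benzyl ester of 3-bromopyrrole-2-carboxylic acid from the start. Remove Ts under mild, non-hydrolytic conditions (Mg/MeOH), then cleave the ester and the OBn group together in a single hydrogenolysis.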